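The initiator in this flask decays slowly, with a half-life of 117 s against the 12 s of the run, and I work from that slowness.

    initiator → 2 initiating radical (k1 = 0.0059 s⁻¹)
    free monomer + initiating radical → growing radical + monomer in chains (k2 = 1.2 × 10⁸ L mol⁻¹ s⁻¹)
    free monomer + growing radical → monomer in chains + growing radical, rate k3*[growing radical]*[free monomer] (k3 = 4.4 × 10⁶ L mol⁻¹ s⁻¹)
    2 growing radical → dead chain (k4 = 9 × 10⁷ L mol⁻¹ s⁻¹)

free monomer 2.0 mM; initiator 3.2 µM; time 12 s

- average number of monomer units in a chain (living and dead chains, two that joined counted as one) at 12 s
- part of the free monomer that has reacted at 12 s

- where a step has two of a species, its rate is k times that concentration squared, and two are used at each turn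
- the average divides the monomer in chains by the number of chains, living and dead together; two radicals that join make one chain
- run time (flask): 12 s

**Radical level.** I take the growing radical to be lost in pairs as fast as the initiator supplies it, which puts it at 1.45 × 10⁻⁵ mM, and it gets there in about 0.384 s, short against the run: a steady state.

**Chain ratio.** I divide the rate at which free monomer enters chains by the rate at which dead chains appear, so that time drops out: the propagation constant times free monomer, over the termination constant times growing radical. This is the kinetic chain length counted per dead chain, not per radical. At the charge it is 6750 units, and while the radical level holds it falls in step with free monomer.

**When you come.** I expect 53.5% of the free monomer reacted, 93.2% of the initiator left, and the ratio averaged over the run at 4720 units per chain. Add no initiator: the radical level stands in the denominator of my ratio.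

**Forecast, result.** The forecast, with radicals that “nearly all pair up”, gives 4600 and 52%, a little below mine; the flask reads 4610 and 52.1%.

**Two clocks.** At 5.03 s this flask's free monomer has a half-life of 11 s by propagation, shorter than the initiator's 120 s, and at the asked time 48% of the free monomer stands beside 93% of the initiator, with my reckoned chain ratio down to 3240 units. The same flask read at 20 s gets an averaged ratio of 3820 units by my reckoning, and it reads 3890.

The numbers of this flask were drawn at random within sensible limits; the result is computed.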